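A small charge of catalyst, 0.1 mol%, turns substrate into target, and in both earlier runs the target peak climbs and then sinks while substrate still feeds it. So the first question is how fast target fades.

| flask | substrate | gas phase | catalyst | remark | time |
|---|---|---|---|---|---|
| spring | 0.67 M | 200 mM (held) | 0.1 mol% | run made earlier |  |
| autumn | 2 M | 200 mM (held) | 0.1 mol% | run made earlier |  |
| Wednesday's | 1.0 M | 200 mM (held) | 0.1 mol% |  | 50 min |
| Saturday's | 1.0 M | 200 mM (held) | 0.2 mol% |  | 50 min |

| run | time / min | target / % | substrate / % |
|---|---|---|---|
| spring | 4.00 | 12.2 | 82.7 |
| spring | 10.0 | 28.4 | 58.5 |
| spring | 20.0 | 29.0 | 30.1 |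
| spring | 30.0 | 24.4 | 16.9 |
| autumn | 8.00 | 33.7 | 54.5 |
| autumn | 15.0 | 41.7 | 23.9 |
| autumn | 25.0 | 30.3 | 3.4 |
| autumn | 30.0 | 22.5 | 1.1 |

(standard deviation of a reading: 1 percentage point)

- which of the two there is more of at the end, Wednesday's (target / isomer of the product)
- which of the two there is more of at the end, Saturday's (target / isomer of the product)
- final target, as a percentage of the substrate charged, in Wednesday's
- final target, as a percentage of the substrate charged, in Saturday's

- at the start none of the gas phase is in solution

In the autumn run, between 15.0 min and 25.0 min, substrate fell and target fell too. If reacted substrate becomes target, target lost 32 percentage points in that stretch, from a mean of 36.0%. That gives my reading of the fading half-life, 7.82 min, the time in which target halves, unfed, so long as it goes on fading at that pace.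
The asked 50 min is 6.39 such half-lives, so the next question is when the feed stops.

Saturday's flask holds 2.00 mM catalyst, the same as autumn's 2.00 mM, on half the substrate. Autumn's substrate was down to 1.1% at 30.0 min, so I let Saturday's stand like autumn at that time, with 22.5% target, and fade unfed from there: 3.82%, my own rough figure for Saturday's. Wednesday's, with half that catalyst, I expect to feed later and stand higher. If what fades becomes the isomer of the product, the isomer leads in both flasks.

The forecast says isomer of the product for Wednesday's with 7.6% target, and isomer of the product for Saturday's with 4.1% target, on the ground “More catalyst therefore just makes target earlier”. Its Saturday's figure comes from its own integration, not from my reckoning.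

The flask gives isomer of the product in Wednesday's, with 11.1% target, and isomer of the product in Saturday's, with 8.10% target.

    gas phase ⇌ dissolved gas, rate k1*(csat - [dissolved gas]) (kL = 0.0180 s⁻¹)
    substrate + dissolved gas + catalyst → catalyst + target (k = 8.20 M⁻² s⁻¹)
    target ⇌ isomer of the product (K = 18.0, k = 0.00140 s⁻¹)

The forecast stands on all four counts. Left ten times as long, Saturday's still holds 5.26% target, a floor that the flask has and the forecast's number doesn't. So let the excess over that floor fade with 7.82 min: from 27.8% at 25.0 min it gives 7.72% for Saturday's at the asked time. Read at 39.1 min, Wednesday's stands 6 points from its answer at 50 min; a run that early is the kind that would prove the forecast's 7.6% wrong.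

Saturday's flask read at 30 min takes the same reckoning: the excess fading from 25.0 min gives 19.7% target, and the computed flask holds 20.7%.

(The data are simulated for an exercise; scatter was added.)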